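- I want to know how strongly the rate of making X in the flask responds, at the look (the moment when 30% of the Z are converted), to more L and to twice the E, and I turn this round: in the reckoning below, where L dies as it works, an order in L of exactly 1 goes with no L lost by the look.

common to all: L 0.5 mol%
- green: Z 0.40 M; E 0.60 equiv; run made earlier
- blue: Z 0.60 M; E 0.60 equiv; run made earlier
- violet: Z 0.80 M; E 0.30 equiv; run made earlier
- flask: Z 0.80 M; E 0.600 equiv

- green (time / min: X / %, Z / %): 1.50: 18, 84; 5.00: 31, 68; 8.00: 39, 64; 12.0: 42, 52; 20.0: 48, 48
- blue (time / min: X / %, Z / %): 4.00: 35, 61; 8.00: 50, 49; 10.0: 54, 49; 15.0: 53, 45; 20.0: 54, 44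
- violet (time / min: X / %, Z / %): 4.00: 24, 75; 8.00: 27, 73; 10.0: 27, 72; 15.0: 31, 71; 20.0: 31, 72

(standard deviation of a reading: 2 percentage points)

- apparent order in L when 30% of the Z are converted (percent change of the rate of making X for one percent more L charged)
- factor on the rate of making X when 30% of the Z are converted if E is charged twice over

- the analysis behind the earlier runs scatters by 2 percentage points, standard deviation

- Blue reads X at 54% after 20.0 min with 0.60 equiv of E, the limiting reagent, charged, and I read that shortfall as L dying at a steady first-order rate while the rate follows [L][Z][E].
- I call the dose the sum, over conversion, of one over the product of the share of Z left and the E left per Z charged; the dose at blue's stall reads 3.82, a reading that carries the scatter of the X behind it.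
- On that reading, at fixed loading, this lifetime allowance scales with the square of [Z] as charged, so the flask's allowance, the total dose its L can deliver, reads 6.78.
- Reaching the look costs the flask a dose of 0.841, a spent share of 12.4%, and on this reading the order is one over the share unspent, so I commit to 1.14; on the same rule an order of 2 needs a spent share of 0.5.
- With E charged twice over, [E] at the look stands 3.00 times higher and less of the allowance is spent, so the same rule gives me a factor of 3.25, and the allowance puts the flask's stall at X = 58.3%.
- The forecast, which differs from my reckoning, gives an order of 1 (0.7 to 2.2) and a factor of 3.1 (2.2 to 3.5), judging that catalyst death “fits the rates worse”.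
- The flask gives an order of 1.2 and a factor of 2.18.

    E + L ⇌ D (K = 2.32 /M, k = 2.31 /M/s)
    Z + D → G (k = 45.7 /M/s)
    G → L + X (k = 1.50 /s)
    L → J (k = 0.00228 /s)

- My factor stands above the flask's, and in the flask the equilibrium constant of E + L into D times [E] as charged is 1.1. The allowance of 6.78 gave a stall at 58.3%, and the flask's X stands at 57.6% after 15.0 min and 58.7% after 150 min. Violet has the same [Z] and loading as the flask, so the same allowance gives it a stall at 29.8%, and its X reads 31% after 20.0 min.

The readings are calculated on assumed constants; scatter was added.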